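Ring A (C1–C4, C5, C10) is disconnected at C4–C5 and C1–C10. The key step is a Lewis-acid-catalysed Diels–Alder reaction between a carene-derived cyclohexenone that already is ring B (C9 carbonyl, C5=C10 double bond, C7 isopropenyl, C8 silyloxy) and (Z)-3-silyloxypenta-1,3-diene. It exploits the fact that the C3 oxygen of ring A sits para to C10, the α-carbon of an oxygenated C9. In one operation it closes ring A, creates the C5 quaternary centre and the cis C5/C10 fusion anti to the C7 isopropenyl group, and delivers C3 and C9 as differentiated carbonyl equivalents. C4, C3 and C9 are then adjusted by equilibration, dissolving-metal reduction and SN2 inversion.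

Key step: step 7

Remark: decalins carry eremophilane numbering (ring A = C1–C4, C5, C10; ring B = C5–C10; C11–C13 = isopropenyl on C7), β is the face of the C5 methyl, (+)-3-carene is taken as (1S,6R), and 9 and 10 are drawn without a C4 descriptor because both C4 epimers converge in step 8.

Step 1
Reactants: 1 (+)-3-carene
Product: 2 car-3-en-5-one [(1R,6S)-4,7,7-trimethylbicyclo[4.1.0]hept-3-en-2-one]
Conditions: t-BuOOH, Cr(CO)6 (cat.), MeCN, reflux
Reagents that add atoms: tert-butyl hydroperoxide, CC(C)(C)OO
Why: Chromium-catalysed allylic oxidation converts the ring CH2 that is both allylic and cyclopropylcarbinyl into the enone carbonyl and leaves the two ring stereocentres untouched.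

Step 2
Reactants: 2 car-3-en-5-one
Product: 3 (S)-5-(2-hydroxypropan-2-yl)-3-methylcyclohex-2-en-1-one
Conditions: H2SO4 (0.5 M aq.), THF, 40 °C
Reagents that add atoms: water, O
Why: Acid-catalysed homoconjugate addition of water to the cyclopropyl ketone cleaves the cyclopropane bond α to the carbonyl towards the tertiary cation, which gives the m-menthane skeleton and does not involve the stereocentre that becomes C7.

Step 3
Reactants: 3 (S)-5-(2-hydroxypropan-2-yl)-3-methylcyclohex-2-en-1-one
Product: 4 (S)-3-methyl-5-(prop-1-en-2-yl)cyclohex-2-en-1-one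
Conditions: Burgess reagent, PhMe, 60 °C
Reagents that add atoms: none
Why: Burgess dehydration is a syn-Ei elimination of the sulfamate that should take one of the six unhindered methyl hydrogens instead of the ring methine and so give the isopropenyl group without acid-type isomerisation.

Step 4
Reactants: 4 (S)-3-methyl-5-(prop-1-en-2-yl)cyclohex-2-en-1-one
Product: 5 (5R,6R)-6-hydroxy-3-methyl-5-(prop-1-en-2-yl)cyclohex-2-en-1-one
Conditions: LDA, THF, –78 °C; 2-(phenylsulfonyl)-3-phenyloxaziridine; aq. NH4Cl
Reagents that add atoms: 2-(phenylsulfonyl)-3-phenyloxaziridine (Davis oxaziridine), O=S(=O)(c1ccccc1)N1OC1c1ccccc1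
Why: Kinetic α′-deprotonation gives the cross-conjugated enolate, and Davis enolate hydroxylation should occur anti to the adjacent isopropenyl group, setting the future C8 oxygen trans to it.

Step 5
Reactants: 5 (5R,6R)-6-hydroxy-3-methyl-5-(prop-1-en-2-yl)cyclohex-2-en-1-one
Product: 6 (5R,6R)-3-methyl-5-(prop-1-en-2-yl)-6-(triisopropylsilyloxy)cyclohex-2-en-1-one
Conditions: TIPSOTf, 2,6-lutidine, CH2Cl2, –78 → 0 °C
Reagents that add atoms: triisopropylsilyl trifluoromethanesulfonate, CC(C)[Si](C(C)C)(C(C)C)OS(=O)(=O)C(F)(F)F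
Why: Silyl triflate silylation of the secondary alcohol; TIPS is chosen because it resists migration to the neighbouring oxygen under the basic conditions of steps 8 and 9.

Step 6
Reactants: 7 pent-1-en-3-one
Product: 8 (Z)-3-(tert-butyldimethylsilyloxy)penta-1,3-diene
Conditions: TBSOTf, Et3N, CH2Cl2, 0 °C
Reagents that add atoms: tert-butyldimethylsilyl trifluoromethanesulfonate, CC(C)(C)[Si](C)(C)OS(=O)(=O)C(F)(F)F
Why: Soft enolisation of the ethyl ketone gives the 2-silyloxydiene, the Z enol ether (methyl cis to oxygen) being the usual outcome of amine/silyl triflate enolisation.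

Step 7
Reactants: 6 (5R,6R)-3-methyl-5-(prop-1-en-2-yl)-6-(triisopropylsilyloxy)cyclohex-2-en-1-one; 8 (Z)-3-(tert-butyldimethylsilyloxy)penta-1,3-diene
Product: 9 3-(tert-butyldimethylsilyloxy)-8α-(triisopropylsilyloxy)-10βH-eremophila-2,11-dien-9-one (C4 epimers)
Conditions: Tf2NH (10 mol %), CH2Cl2, –78 → –40 °C; pyridine quench
Reagents that add atoms: none
Why: Silyl triflimide formed in situ from Tf2NH and 8 activates the enone; the enol-ether terminus C4 of 8 bonds to the methyl-bearing β-carbon C5 and the resulting ring-B silyl enol ether closes onto the silylated vinyl ketone (C10–C1), an asynchronous Diels–Alder (Mukaiyama–Michael/Michael) pathway that regenerates the silyl catalyst. The closest known reaction type is the triflimide- or aluminium-Lewis-acid-promoted Diels–Alder reaction of 2-silyloxydienes with β,β-disubstituted cyclohexenones that builds quaternary centres. Ring A is closed by a [4+2] cycloaddition that forms both σ-bonds (C4–C5 and C1–C10) and leaves the C2=C3 silyl enol ether. C5 and C10 arise by suprafacial addition to the C5=C10 bond on the face anti to the pseudo-equatorial C7 isopropenyl group, which gives the cis fusion with the C5 methyl cis to the isopropenyl group; C4 depends on the endo/exo mode (endo would place its methyl trans to the C5 methyl) and is not relied upon because step 8 equilibrates it. The step needs the para regiochemistry (C3–O para to the C9 carbonyl), secured by matching the largest HOMO coefficient of the diene at C4 with the enone β-carbon C5, and needs π-facial selectivity, secured by the C7 substituent.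

Step 8
Reactants: 9 3-(tert-butyldimethylsilyloxy)-8α-(triisopropylsilyloxy)-10βH-eremophila-2,11-dien-9-one
Product: 12 9α-hydroxy-8α-(triisopropylsilyloxy)-10βH-eremophil-11-en-3-one, via 9α-alcohol enol ether 10 (not isolated), via 4-epi ketone 11 (not isolated)
Conditions: L-Selectride, THF, –78 °C; then NaOMe (cat.), MeOH, 0 °C → rt; aq. NH4Cl
Reagents that add atoms: none
Why: Bulky-hydride reduction should occur from the equatorial β side because axial approach is blocked by C4, giving the axial 9α-alcohol, and methoxide then cleaves the silyl enol ether and equilibrates C4 through the C3 enolate to the equatorial 4β-methyl epimer (a 4α-methyl group would be syn-axial to C9 in the chair fixed by the equatorial C7 and C8 substituents), so both Diels–Alder epimers converge.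

Step 9
Reactants: 12 9α-hydroxy-8α-(triisopropylsilyloxy)-10βH-eremophil-11-en-3-one
Product: 13 8α-(triisopropylsilyloxy)-10βH-eremophil-11-ene-3α,9α-diol
Conditions: Li, NH3(l), THF, t-BuOH, –78 °C; NH4Cl
Reagents that add atoms: none
Why: Dissolving-metal ketone reduction gives the thermodynamically preferred equatorial 3α-alcohol, trans to the 4β-methyl group, and leaves the isolated alkene and the silyl ether untouched.

Step 10
Reactants: 13 8α-(triisopropylsilyloxy)-10βH-eremophil-11-ene-3α,9α-diol
Product: 14 3α-angeloyloxy-8α-(triisopropylsilyloxy)-10βH-eremophil-11-en-9α-ol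
Conditions: angelic acid, 2,4,6-trichlorobenzoyl chloride, Et3N, PhMe, rt; then 13, PhMe, 75 °C
Reagents that add atoms: angelic acid [(Z)-2-methylbut-2-enoic acid], C/C=C(/C)C(=O)O
Why: Yamaguchi esterification via the mixed anhydride (without DMAP, to keep the Z geometry) should acylate the unhindered equatorial C3–OH, whereas the axial C9–OH flanked by the ring fusion and the OTIPS group should not react.

Step 11
Reactants: 14 3α-angeloyloxy-8α-(triisopropylsilyloxy)-10βH-eremophil-11-en-9α-ol
Product: 15 3α-angeloyloxy-9α-(methanesulfonyloxy)-8α-(triisopropylsilyloxy)-10βH-eremophil-11-ene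
Conditions: MsCl, Et3N, CH2Cl2, 0 °C
Reagents that add atoms: methanesulfonyl chloride, CS(=O)(=O)Cl
Why: Mesylation through sulfene reaches the hindered axial C9–OH with retention of configuration and installs the leaving group for the final inversion.

Step 12
Reactants: 15 3α-angeloyloxy-9α-(methanesulfonyloxy)-8α-(triisopropylsilyloxy)-10βH-eremophil-11-ene
Product: 16 3α-angeloyloxy-9α-(methanesulfonyloxy)-10βH-eremophil-11-en-8α-ol
Conditions: HF·pyridine, pyridine, THF, 0 °C → rt
Reagents that add atoms: none
Why: Buffered fluoride desilylation cleaves the TIPS ether; the cis-disposed mesylate cannot be displaced by the liberated hydroxyl and the esters are stable.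

Step 13
Reactants: 16 3α-angeloyloxy-9α-(methanesulfonyloxy)-10βH-eremophil-11-en-8α-ol
Product: 17 3α-angeloyloxy-9α-(methanesulfonyloxy)-10βH-eremophil-11-en-8-one
Conditions: Dess–Martin periodinane, CH2Cl2, rt
Reagents that add atoms: none
Why: Dess–Martin oxidation forms the C8 ketone under neutral conditions, so the now enolisable C7 centre and the β,γ-unsaturated isopropenyl group are not exposed to base.

Step 14
Reactants: 17 3α-angeloyloxy-9α-(methanesulfonyloxy)-10βH-eremophil-11-en-8-one
Product: 18 3α-angeloyloxy-9β-senecioyloxy-10βH-eremophil-11-en-8-one (target)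
Conditions: senecioic acid (2 equiv), Cs2CO3 (1 equiv), DMF, rt
Reagents that add atoms: senecioic acid (3-methylbut-2-enoic acid), CC(C)=CC(=O)O
Why: SN2 displacement of the axial α-keto mesylate by caesium senecioate should proceed with inversion to the equatorial 9β-ester, which is also the thermodynamically preferred C9 epimer, so the outcome is convergent.

Compound list
1 | (+)-3-carene [(1S,6R)-3,7,7-trimethylbicyclo[4.1.0]hept-3-ene] | CC1=CC[C@@H]2[C@H](C1)C2(C)C | starting material
2 | car-3-en-5-one [(1R,6S)-4,7,7-trimethylbicyclo[4.1.0]hept-3-en-2-one] | CC1=CC(=O)[C@@H]2[C@H](C1)C2(C)C | intermediate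
3 | (S)-5-(2-hydroxypropan-2-yl)-3-methylcyclohex-2-en-1-one | CC(C)(O)[C@H]1CC(C)=CC(=O)C1 | intermediate
4 | (S)-3-methyl-5-(prop-1-en-2-yl)cyclohex-2-en-1-one | C=C(C)[C@H]1CC(C)=CC(=O)C1 | intermediate
5 | (5R,6R)-6-hydroxy-3-methyl-5-(prop-1-en-2-yl)cyclohex-2-en-1-one (OH trans to isopropenyl) | C=C(C)[C@H]1CC(C)=CC(=O)[C@@H]1O | intermediate
6 | (5R,6R)-3-methyl-5-(prop-1-en-2-yl)-6-(triisopropylsilyloxy)cyclohex-2-en-1-one | C=C(C)[C@H]1CC(C)=CC(=O)[C@@H]1O[Si](C(C)C)(C(C)C)C(C)C | intermediate
7 | pent-1-en-3-one (ethyl vinyl ketone) | CCC(=O)C=C | starting material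
8 | (Z)-3-(tert-butyldimethylsilyloxy)penta-1,3-diene | C=C/C(O[Si](C)(C)C(C)(C)C)=C/C | intermediate
9 | 3-(tert-butyldimethylsilyloxy)-8α-(triisopropylsilyloxy)-10βH-eremophila-2,11-dien-9-one (5β-Me, 7β-isopropenyl, C4 epimers) | C=C(C)[C@H]1C[C@@]2(C)[C@H](CC=C(O[Si](C)(C)C(C)(C)C)C2C)C(=O)[C@@H]1O[Si](C(C)C)(C(C)C)C(C)C | intermediate
10 | 3-(tert-butyldimethylsilyloxy)-8α-(triisopropylsilyloxy)-10βH-eremophila-2,11-dien-9α-ol (C4 epimers, not isolated) | C=C(C)[C@H]1C[C@@]2(C)[C@H](CC=C(O[Si](C)(C)C(C)(C)C)C2C)[C@H](O)[C@@H]1O[Si](C(C)C)(C(C)C)C(C)C | intermediate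
11 | 9α-hydroxy-8α-(triisopropylsilyloxy)-4-epi-10βH-eremophil-11-en-3-one (4α-methyl, not isolated) | C=C(C)[C@H]1C[C@@]2(C)[C@H](CCC(=O)[C@H]2C)[C@H](O)[C@@H]1O[Si](C(C)C)(C(C)C)C(C)C | intermediate
12 | 9α-hydroxy-8α-(triisopropylsilyloxy)-10βH-eremophil-11-en-3-one (4β-methyl) | C=C(C)[C@H]1C[C@@]2(C)[C@H](CCC(=O)[C@@H]2C)[C@H](O)[C@@H]1O[Si](C(C)C)(C(C)C)C(C)C | intermediate
13 | 8α-(triisopropylsilyloxy)-10βH-eremophil-11-ene-3α,9α-diol | C=C(C)[C@H]1C[C@@]2(C)[C@H](CC[C@@H](O)[C@@H]2C)[C@H](O)[C@@H]1O[Si](C(C)C)(C(C)C)C(C)C | intermediate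
14 | 3α-angeloyloxy-8α-(triisopropylsilyloxy)-10βH-eremophil-11-en-9α-ol | C=C(C)[C@H]1C[C@@]2(C)[C@H](CC[C@@H](OC(=O)/C(C)=C\C)[C@@H]2C)[C@H](O)[C@@H]1O[Si](C(C)C)(C(C)C)C(C)C | intermediate
15 | 3α-angeloyloxy-9α-(methanesulfonyloxy)-8α-(triisopropylsilyloxy)-10βH-eremophil-11-ene | C=C(C)[C@H]1C[C@@]2(C)[C@H](CC[C@@H](OC(=O)/C(C)=C\C)[C@@H]2C)[C@H](OS(C)(=O)=O)[C@@H]1O[Si](C(C)C)(C(C)C)C(C)C | intermediate
16 | 3α-angeloyloxy-9α-(methanesulfonyloxy)-10βH-eremophil-11-en-8α-ol | C=C(C)[C@H]1C[C@@]2(C)[C@H](CC[C@@H](OC(=O)/C(C)=C\C)[C@@H]2C)[C@H](OS(C)(=O)=O)[C@@H]1O | intermediate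
17 | 3α-angeloyloxy-9α-(methanesulfonyloxy)-10βH-eremophil-11-en-8-one | C=C(C)[C@H]1C[C@@]2(C)[C@H](CC[C@@H](OC(=O)/C(C)=C\C)[C@@H]2C)[C@H](OS(C)(=O)=O)C1=O | intermediate
18 | 3α-angeloyloxy-9β-senecioyloxy-10βH-eremophil-11-en-8-one | C=C(C)[C@H]1C[C@@]2(C)[C@H](CC[C@@H](OC(=O)/C(C)=C\C)[C@@H]2C)[C@@H](OC(=O)C=C(C)C)C1=O | target

Total step count: 14. Longest linear sequence: 13 steps (steps 1–5 and 7–14).

Steps most likely to fail

Step 7. The cycloaddition may stall at the hindered β,β-disubstituted enone, or the diene may be lost by protodesilylation before the second bond forms. The fallback makes the two bonds one after the other. Starting from 6 and 8, a stoichiometric TiCl4-mediated Mukaiyama–Michael addition (CH2Cl2, –78 °C, aqueous work-up) would give the open-chain enone 5-methyl-5-(3-oxopent-4-en-2-yl)-3-(prop-1-en-2-yl)-2-(triisopropylsilyloxy)cyclohexan-1-one F1. Soft enolisation of its ring ketone with TBSOTf/Et3N would then trigger the intramolecular Michael closure onto the vinyl ketone and trap the new enolate as the silyl enol ether, returning to 9.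

Step 14. The substitution at the hindered α-keto carbon may be overtaken by elimination or by base-mediated enolisation at C7. The fallback replaces inversion by retention followed by equilibration. Starting from 14, the axial alcohol would be acylated with 3-methylbut-2-enoyl chloride/DMAP to the 9α-senecioate 3α-angeloyloxy-9α-senecioyloxy-8α-(triisopropylsilyloxy)-10βH-eremophil-11-ene F2. Desilylation with HF·pyridine would give 3α-angeloyloxy-9α-senecioyloxy-10βH-eremophil-11-en-8α-ol F3, and Dess–Martin oxidation the C9 epimer of the target, 3α-angeloyloxy-9α-senecioyloxy-10βH-eremophil-11-en-8-one F4. Brief treatment with catalytic DBU should then epimerise the axial α-acyloxy ketone to the equatorial ester, arriving at 18.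

Step 3. The elimination may take the ring methine hydrogen and give the isopropylidene isomer, or the double bond may migrate. The fallback avoids any cationic or E2 pathway. Starting from 2, Lewis-acid-promoted homoconjugate opening of the cyclopropyl ketone with PhSeSiMe3/ZnI2 (aqueous work-up) would give the tertiary selenide (S)-3-methyl-5-[2-(phenylselanyl)propan-2-yl]cyclohex-2-en-1-one F5. Oxidation with H2O2/pyridine and selenoxide syn-elimination would return to 4.

Further compounds
F1 | step 7 | 5-methyl-5-(3-oxopent-4-en-2-yl)-3-(prop-1-en-2-yl)-2-(triisopropylsilyloxy)cyclohexan-1-one | C=C(C)[C@H]1C[C@@](C(C)C(=O)C=C)(C)CC(=O)[C@@H]1O[Si](C(C)C)(C(C)C)C(C)C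
F2 | step 14 | 3α-angeloyloxy-9α-senecioyloxy-8α-(triisopropylsilyloxy)-10βH-eremophil-11-ene | C=C(C)[C@H]1C[C@@]2(C)[C@H](CC[C@@H](OC(=O)/C(C)=C\C)[C@@H]2C)[C@H](OC(=O)C=C(C)C)[C@@H]1O[Si](C(C)C)(C(C)C)C(C)C
F3 | step 14 | 3α-angeloyloxy-9α-senecioyloxy-10βH-eremophil-11-en-8α-ol | C=C(C)[C@H]1C[C@@]2(C)[C@H](CC[C@@H](OC(=O)/C(C)=C\C)[C@@H]2C)[C@H](OC(=O)C=C(C)C)[C@@H]1O
F4 | step 14 | 3α-angeloyloxy-9α-senecioyloxy-10βH-eremophil-11-en-8-one | C=C(C)[C@H]1C[C@@]2(C)[C@H](CC[C@@H](OC(=O)/C(C)=C\C)[C@@H]2C)[C@H](OC(=O)C=C(C)C)C1=O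
F5 | step 3 | (S)-3-methyl-5-[2-(phenylselanyl)propan-2-yl]cyclohex-2-en-1-one | CC(C)([Se]c1ccccc1)[C@H]1CC(C)=CC(=O)C1
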